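**Plan** (chroman atoms O1, C2–C8a; side chain C1'–C13')
1. Cuts: C3'–C4' in the side chain; then, in the pyran ring, O1–C8a (aryl ether) and C4–C4a (aryl–alkyl); and C4'–C5' beside a temporary C5'≡C6' triple bond.
2. Forward, left half: a benzene carrying I (future C4a), Br (C8a) and Cl (C6) takes up (R)-linalool by B-alkyl Suzuki coupling (C4–C4a); palladium etherification closes the pyran ring (O1–C8a); Cl is exchanged for OBn and the prenyl end is cut back to a 3-bromopropyl arm.
3. Forward, right half: (R)-citronellal is homologated to a terminal alkyne and added to acetaldehyde, giving the C4'–C13' propargylic bromide as a mixture of C4' epimers.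
4. The halves are joined at C3'–C4' by a nickel-catalysed stereoconvergent alkyl–alkyl coupling; hydrogenation then removes the alkyne, the remote alkene and the benzyl group.
5. Stereochemistry: C2 from (R)-linalool (its C–O bond is never broken), C8' from (R)-citronellal, C4' from the chiral nickel catalyst acting on the epimer mixture.
6. Enabling feature: C4' is a secondary, methyl-bearing carbon whose neighbour C5' can carry a C5'≡C6' triple bond; this makes C4' propargylic and its radical planar, so both bromide epimers become equivalent.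

Key step: step 11

Assumption: (R)-(−)-linalool and (R)-(+)-citronellal are used at the highest enantiomeric purity on offer, since C2 and C8' are carried through unchanged, whereas C4' rests on catalyst control.

**Step 1**
Reactants: 1 4-chloro-2,5-dimethylaniline
Product: 2 4-chloro-2-iodo-3,6-dimethylaniline
Conditions: NIS (1.05 equiv), MeCN, 0 °C → rt
Reagents that add atoms: N-iodosuccinimide, O=C1CCC(=O)N1I
Why: Electrophilic aromatic iodination is steered by the amino group to its only free ortho position (the future C4a), the para position being blocked by chlorine and the other ortho position by methyl.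

**Step 2**
Reactants: 2 4-chloro-2-iodo-3,6-dimethylaniline
Product: 4 2-bromo-5-chloro-3-iodo-1,4-dimethylbenzene, via arenediazonium bromide 3 (not isolated)
Conditions: NaNO2, 48% aq. HBr, MeCN, 0 °C; then CuBr, 60 °C
Reagents that add atoms: hydrobromic acid, Br
Why: Sandmeyer reaction, in which diazotisation and copper-mediated bromide transfer replace the amino group by bromine at the future C8a without touching the C–I or C–Cl bonds.

**Step 3**
Reactants: 5 (R)-linalool [(3R)-3,7-dimethylocta-1,6-dien-3-ol]; 4 2-bromo-5-chloro-3-iodo-1,4-dimethylbenzene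
Product: 7 (3R)-1-(2-bromo-5-chloro-3,6-dimethylphenyl)-3,7-dimethyloct-6-en-3-ol, via B-alkyl-9-BBN adduct 6 (not isolated)
Conditions: 9-BBN (1.2 equiv to 5), THF, 0 °C → rt; then 4, Pd(dppf)Cl2 (5 mol%), AsPh3 (10 mol%), Cs2CO3, DMF/H2O, 50 °C
Reagents that add atoms: none
Why: 9-BBN should hydroborate the monosubstituted vinyl group far faster than the trisubstituted alkene and place boron on the terminal carbon, and the B-alkyl Suzuki–Miyaura coupling should then engage C–I in preference to C–Br and C–Cl, forming C4–C4a with the carbinol stereocentre untouched.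

**Step 4**
Reactants: 7 (3R)-1-(2-bromo-5-chloro-3,6-dimethylphenyl)-3,7-dimethyloct-6-en-3-ol
Product: 8 (2R)-6-chloro-2,5,8-trimethyl-2-(4-methylpent-3-en-1-yl)-3,4-dihydro-2H-chromene
Conditions: Pd(OAc)2 (3 mol%), 2-(di-tert-butylphosphino)-1,1'-binaphthyl (4 mol%), Cs2CO3, toluene, 80 °C
Reagents that add atoms: none
Why: Intramolecular Buchwald–Hartwig-type C–O coupling closes the six-membered pyran ring at O1–C8a through a tertiary alkoxide that has no hydrogen on its carbinol carbon to divert the palladium alkoxide, reacts at C–Br rather than the slower C–Cl, and retains the linalool configuration at C2 because only the O–H bond of the alcohol is broken.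

**Step 5**
Reactants: 8 (2R)-6-chloro-2,5,8-trimethyl-2-(4-methylpent-3-en-1-yl)-3,4-dihydro-2H-chromene
Product: 9 (2R)-6-(benzyloxy)-2,5,8-trimethyl-2-(4-methylpent-3-en-1-yl)-3,4-dihydro-2H-chromene
Conditions: BnOH (2 equiv), [Pd(allyl)Cl]2 (1.5 mol%), RockPhos (4.5 mol%), Cs2CO3, toluene, 90 °C
Reagents that add atoms: benzyl alcohol, OCc1ccccc1
Why: Palladium-catalysed C–O cross-coupling of an aryl chloride with a primary alcohol, in which the bulky biaryl phosphine favours C–O reductive elimination over β-hydride elimination, installs the C6 oxygen already protected as its benzyl ether.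

**Step 6**
Reactants: 9 (2R)-6-(benzyloxy)-2,5,8-trimethyl-2-(4-methylpent-3-en-1-yl)-3,4-dihydro-2H-chromene
Product: 11 3-[(2S)-6-(benzyloxy)-2,5,8-trimethyl-3,4-dihydro-2H-chromen-2-yl]propan-1-ol, via aldehyde 10 (not isolated)
Conditions: OsO4 (2 mol%), NaIO4 (4 equiv), 2,6-lutidine, 1,4-dioxane/H2O, rt; extractive work-up; then NaBH4, MeOH, 0 °C
Reagents that add atoms: sodium periodate, [Na+].[O-]I(=O)(=O)=O; osmium tetroxide (oxygen carrier), O=[Os](=O)(=O)=O
Why: Lemieux–Johnson cleavage (OsO4-catalysed dihydroxylation and periodate glycol fission) removes the isopropylidene end as acetone without exposing the electron-rich arene to ozone, and borohydride reduces the aldehyde to the primary alcohol at C3'.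

**Step 7**
Reactants: 11 3-[(2S)-6-(benzyloxy)-2,5,8-trimethyl-3,4-dihydro-2H-chromen-2-yl]propan-1-ol
Product: 12 (2S)-6-(benzyloxy)-2-(3-bromopropyl)-2,5,8-trimethyl-3,4-dihydro-2H-chromene
Conditions: CBr4, PPh3, CH2Cl2, 0 °C
Reagents that add atoms: carbon tetrabromide, BrC(Br)(Br)Br
Why: The Appel reaction converts the primary alcohol into the bromide under neutral conditions that leave the benzyl ether and the chroman untouched.

**Step 8**
Reactants: 13 (R)-citronellal [(3R)-3,7-dimethyloct-6-enal]
Product: 14 (4R)-4,8-dimethylnon-7-en-1-yne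
Conditions: dimethyl (1-diazo-2-oxopropyl)phosphonate, K2CO3, MeOH, 0 °C → rt
Reagents that add atoms: dimethyl (1-diazo-2-oxopropyl)phosphonate, CC(=O)C(=[N+]=[N-])P(=O)(OC)OC
Why: Seyferth–Gilbert homologation in its Ohira–Bestmann form turns the aldehyde into the terminal alkyne (the new carbon becomes C5') under mildly basic conditions, and the stereocentre, being β to the carbonyl, cannot epimerise.

**Step 9**
Reactants: 14 (4R)-4,8-dimethylnon-7-en-1-yne
Product: 16 (6R)-6,10-dimethylundec-9-en-3-yn-2-ol (both C2 epimers), via lithium acetylide 15 (not isolated)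
Conditions: n-BuLi, THF, −78 °C; then MeCHO, −78 → 0 °C; H2O
Reagents that add atoms: acetaldehyde, CC=O
Why: Addition of the lithium acetylide to acetaldehyde builds C4' with its methyl group, and the new carbinol centre is left uncontrolled on purpose because it is erased in step 11.

**Step 10**
Reactants: 16 (6R)-6,10-dimethylundec-9-en-3-yn-2-ol
Product: 17 (6R)-2-bromo-6,10-dimethylundec-9-en-3-yne (both C2 epimers)
Conditions: CBr4, PPh3, CH2Cl2, −20 → 0 °C
Reagents that add atoms: carbon tetrabromide, BrC(Br)(Br)Br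
Why: Appel bromination of the secondary propargylic alcohol gives the bromide, whose configuration (like any allenyl bromide formed by transposition) is irrelevant because all these halides lead to the same propargyl radical in step 11.

**Step 11**
Reactants: 12 (2S)-6-(benzyloxy)-2-(3-bromopropyl)-2,5,8-trimethyl-3,4-dihydro-2H-chromene; 17 (6R)-2-bromo-6,10-dimethylundec-9-en-3-yne
Product: 19 (2R)-6-(benzyloxy)-2,5,8-trimethyl-2-[(4S,8R)-4,8,12-trimethyltridec-11-en-5-yn-1-yl]-3,4-dihydro-2H-chromene, via alkylzinc bromide 18 (not isolated)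
Conditions: Zn dust, I2 (5 mol%), DMA, 70 °C (12 → 18, 1.4 equiv); then 17 (1.0 equiv), NiCl2·glyme (10 mol%), i-Pr-Pybox (13 mol%; the antipode that gives the 4'S alkyne), DMA/THF, −10 °C
Reagents that add atoms: none
Why: Zinc inserts into the primary C–Br bond of 12 and the resulting 18 transmetalates to a nickel–pybox complex, whose monovalent alkylnickel form abstracts bromine from either C4' epimer of 17 to give the same planar propargyl radical, which recombines at nickel and leaves by C(sp3)–C(sp3) reductive elimination as the C3'–C4' bond. The closest known reaction type is the nickel/pybox-catalysed enantioconvergent Negishi coupling of racemic secondary propargylic bromides with organozinc halides. No ring is closed. The new stereocentre C4' is controlled by the chiral ligand alone, the centres at C2 and C8' being too far away to matter, so the epimer mixture is funnelled into one configuration (4'S by the sequence rule while the alkyne is present, 4'R after saturation), and the ligand antipode is confirmed on a model bromide before the fragments are committed. The step needs bond formation at the propargylic and not the allenyl terminus, which is secured because C4' carries only methyl and hydrogen while the allenyl terminus C6' carries the alkyl chain and would become a fully substituted carbon. It also needs the benzyl ether, the chroman and the trisubstituted alkene to stand by, which they should because neither alkylzinc halides nor the nickel catalyst engage them.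

**Step 12**
Reactants: 19 (2R)-6-(benzyloxy)-2,5,8-trimethyl-2-[(4S,8R)-4,8,12-trimethyltridec-11-en-5-yn-1-yl]-3,4-dihydro-2H-chromene
Product: 21 β-tocopherol [(2R)-2,5,8-trimethyl-2-[(4R,8R)-4,8,12-trimethyltridecyl]-3,4-dihydro-2H-chromen-6-ol], via O-benzyl-β-tocopherol 20 (not isolated)
Conditions: H2 (1 atm), PtO2, EtOAc, rt; filter; then H2 (1 atm), 10% Pd/C, EtOAc/EtOH, rt; work-up under argon
Reagents that add atoms: none
Why: Heterogeneous hydrogenation saturates the alkyne and the remote alkene over platinum, which is much less prone than palladium to double-bond migration into the C4' stereocentre, and palladium-catalysed hydrogenolysis then frees the phenol.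

**Compound list**
1 | 4-chloro-2,5-dimethylaniline | Cc1cc(Cl)c(C)cc1N | starting material
2 | 4-chloro-2-iodo-3,6-dimethylaniline | Cc1cc(Cl)c(C)c(I)c1N | intermediate
3 | 4-chloro-2-iodo-3,6-dimethylbenzenediazonium bromide | Cc1cc(Cl)c(C)c(I)c1[N+]#N.[Br-] | intermediate
4 | 2-bromo-5-chloro-3-iodo-1,4-dimethylbenzene | Cc1cc(Cl)c(C)c(I)c1Br | intermediate
5 | (R)-(−)-linalool, (3R)-3,7-dimethylocta-1,6-dien-3-ol | O[C@](C)(CCC=C(C)C)C=C | starting material
6 | (3S)-1-(9-borabicyclo[3.3.1]nonan-9-yl)-3,7-dimethyloct-6-en-3-ol | O[C@](C)(CCC=C(C)C)CCB1C2CCCC1CCC2 | intermediate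
7 | (3R)-1-(2-bromo-5-chloro-3,6-dimethylphenyl)-3,7-dimethyloct-6-en-3-ol | O[C@](C)(CCC=C(C)C)CCc1c(C)c(Cl)cc(C)c1Br | intermediate
8 | (2R)-6-chloro-2,5,8-trimethyl-2-(4-methylpent-3-en-1-yl)-3,4-dihydro-2H-chromene | Cc1cc(Cl)c(C)c2c1O[C@](C)(CCC=C(C)C)CC2 | intermediate
9 | (2R)-6-(benzyloxy)-2,5,8-trimethyl-2-(4-methylpent-3-en-1-yl)-3,4-dihydro-2H-chromene | Cc1cc(OCc3ccccc3)c(C)c2c1O[C@](C)(CCC=C(C)C)CC2 | intermediate
10 | 3-[(2S)-6-(benzyloxy)-2,5,8-trimethyl-3,4-dihydro-2H-chromen-2-yl]propanal | Cc1cc(OCc3ccccc3)c(C)c2c1O[C@](C)(CCC=O)CC2 | intermediate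
11 | 3-[(2S)-6-(benzyloxy)-2,5,8-trimethyl-3,4-dihydro-2H-chromen-2-yl]propan-1-ol | Cc1cc(OCc3ccccc3)c(C)c2c1O[C@](C)(CCCO)CC2 | intermediate
12 | (2S)-6-(benzyloxy)-2-(3-bromopropyl)-2,5,8-trimethyl-3,4-dihydro-2H-chromene | Cc1cc(OCc3ccccc3)c(C)c2c1O[C@](C)(CCCBr)CC2 | intermediate
13 | (R)-(+)-citronellal, (3R)-3,7-dimethyloct-6-enal | O=CC[C@H](C)CCC=C(C)C | starting material
14 | (4R)-4,8-dimethylnon-7-en-1-yne | C#CC[C@H](C)CCC=C(C)C | intermediate
15 | [(4R)-4,8-dimethylnon-7-en-1-yn-1-yl]lithium | [Li]C#CC[C@H](C)CCC=C(C)C | intermediate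
16 | (6R)-6,10-dimethylundec-9-en-3-yn-2-ol, both C2 epimers | CC(O)C#CC[C@H](C)CCC=C(C)C | intermediate
17 | (6R)-2-bromo-6,10-dimethylundec-9-en-3-yne, both C2 epimers | CC(Br)C#CC[C@H](C)CCC=C(C)C | intermediate
18 | {3-[(2S)-6-(benzyloxy)-2,5,8-trimethyl-3,4-dihydro-2H-chromen-2-yl]propyl}zinc bromide | Cc1cc(OCc3ccccc3)c(C)c2c1O[C@](C)(CCC[Zn]Br)CC2 | intermediate
19 | (2R)-6-(benzyloxy)-2,5,8-trimethyl-2-[(4S,8R)-4,8,12-trimethyltridec-11-en-5-yn-1-yl]-3,4-dihydro-2H-chromene | Cc1cc(OCc3ccccc3)c(C)c2c1O[C@](C)(CCC[C@H](C)C#CC[C@H](C)CCC=C(C)C)CC2 | intermediate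
20 | O-benzyl-β-tocopherol, (2R)-6-(benzyloxy)-2,5,8-trimethyl-2-[(4R,8R)-4,8,12-trimethyltridecyl]-3,4-dihydro-2H-chromene | Cc1cc(OCc3ccccc3)c(C)c2c1O[C@](C)(CCC[C@H](C)CCC[C@H](C)CCCC(C)C)CC2 | intermediate
21 | β-tocopherol, (2R)-2,5,8-trimethyl-2-[(4R,8R)-4,8,12-trimethyltridecyl]-3,4-dihydro-2H-chromen-6-ol | Cc1cc(O)c(C)c2c1O[C@](C)(CCC[C@H](C)CCC[C@H](C)CCCC(C)C)CC2 | target

Note on descriptors: the changes at the carbinol carbon (3R in 5 and 7, 3S in 6), at C2 (R in 8, 9, 19–21; S in 10–12, 18) and at C4' (S in 19, R in 20 and 21) follow from the sequence rule only; no bond at these centres is made or broken in those steps.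

**Totals**
Total step count: 12. Longest linear sequence: 9 steps (steps 1–7, 11, 12); the right half takes 3 steps (8–10).

**Steps most likely to fail**

Step 11. What may go wrong: loss of enantiofacial discrimination at nickel for an alkyne that carries only a plain primary alkyl group, competing bond formation at the allenyl terminus, and dehydrobromination of the propargylic bromide. Fallback: an anilide replaces the alkyne as the radical-stabilising group, the best-documented electrophile class for enantioconvergent coupling with primary alkylzinc halides. The fallback sets out from 13 and from the zinc reagent 18 and returns at 20.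
- Citronellal 13 is condensed with the ylide from (2-carboxyethyl)triphenylphosphonium bromide (NaN(SiMe3)2, THF; Wittig reaction) to (3Z,6R)-6,10-dimethylundeca-3,9-dienoic acid F1.
- Hydrogenation (H2, PtO2, EtOAc) gives (6S)-6,10-dimethylundecanoic acid F2.
- SOCl2 gives (6S)-6,10-dimethylundecanoyl chloride F3, and NBS with catalytic HBr brominates it at C2 (Hell–Volhard–Zelinsky type) to (6R)-2-bromo-6,10-dimethylundecanoyl chloride F4.
- N-Benzylaniline/Et3N gives (6R)-N-benzyl-2-bromo-6,10-dimethyl-N-phenylundecanamide F5 as both C2 epimers.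
- Negishi coupling of F5 with 18 (NiCl2·glyme, i-Pr-Pybox in the antipode fixed on a model, DMI/THF, 0 °C) should give the α-alkylated anilide (2R,6R)-N-benzyl-2-{3-[(2R)-6-(benzyloxy)-2,5,8-trimethyl-3,4-dihydro-2H-chromen-2-yl]propyl}-6,10-dimethyl-N-phenylundecanamide F6, with the ligand setting C4'.
- LiAlH4 (THF) reduces F6 to (2R,6R)-2-{3-[(2R)-6-(benzyloxy)-2,5,8-trimethyl-3,4-dihydro-2H-chromen-2-yl]propyl}-6,10-dimethylundecan-1-ol F7.
- TsCl/pyridine gives the corresponding 4-methylbenzenesulfonate F8, and LiEt3BH (THF) turns CH2OTs into the C4' methyl group, giving 20, which is debenzylated as in the second stage of step 12.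

Step 5. What may go wrong: sluggish oxidative addition into the hindered, electron-rich C–Cl bond and β-hydride elimination from the palladium benzyloxide, which would return the dechlorinated chroman. Fallback: the oxygen is brought in through boron instead of by direct C–O coupling. The fallback sets out from 8 and returns at 9.
- Miyaura borylation of 8 (Pd2(dba)3, XPhos, B2pin2, KOAc, 1,4-dioxane, 100 °C) gives (2R)-2,5,8-trimethyl-2-(4-methylpent-3-en-1-yl)-6-(4,4,5,5-tetramethyl-1,3,2-dioxaborolan-2-yl)-3,4-dihydro-2H-chromene F9.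
- Oxidation (NaBO3·4H2O, THF/H2O) gives (2R)-2,5,8-trimethyl-2-(4-methylpent-3-en-1-yl)-3,4-dihydro-2H-chromen-6-ol F10.
- Benzylation (BnBr, K2CO3, DMF) gives 9.

Step 3. What may go wrong: slow transmetalation at an iodide flanked by two ortho substituents, so that protodeboronation of the alkylborane and oxidative addition at the C–Br bond gain ground. Fallback: C4–C4a is formed by a Heck reaction instead of a hydroboration/Suzuki sequence. The fallback sets out from 4 and 5 and returns at 7.
- Heck arylation of the vinyl group of 5 with 4 (Pd(OAc)2, Bu4NCl, NaHCO3, DMF, 80 °C) gives (1E,3R)-1-(2-bromo-5-chloro-3,6-dimethylphenyl)-3,7-dimethylocta-1,6-dien-3-ol F11.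
- Diimide (2-nitrobenzenesulfonyl hydrazide, Et3N, CH2Cl2, rt) reduces the disubstituted styrenyl double bond in preference to the trisubstituted one and leaves the aryl halides alone, giving 7.

**Further compounds**
F1 | step 11 | (3Z,6R)-6,10-dimethylundeca-3,9-dienoic acid | OC(=O)C/C=C\C[C@H](C)CCC=C(C)C
F2 | step 11 | (6S)-6,10-dimethylundecanoic acid | OC(=O)CCCC[C@H](C)CCCC(C)C
F3 | step 11 | (6S)-6,10-dimethylundecanoyl chloride | ClC(=O)CCCC[C@H](C)CCCC(C)C
F4 | step 11 | (6R)-2-bromo-6,10-dimethylundecanoyl chloride, both C2 epimers | ClC(=O)C(Br)CCC[C@H](C)CCCC(C)C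
F5 | step 11 | (6R)-N-benzyl-2-bromo-6,10-dimethyl-N-phenylundecanamide, both C2 epimers | O=C(C(Br)CCC[C@H](C)CCCC(C)C)N(Cc1ccccc1)c1ccccc1
F6 | step 11 | (2R,6R)-N-benzyl-2-{3-[(2R)-6-(benzyloxy)-2,5,8-trimethyl-3,4-dihydro-2H-chromen-2-yl]propyl}-6,10-dimethyl-N-phenylundecanamide | Cc1cc(OCc3ccccc3)c(C)c2c1O[C@](C)(CCC[C@H](C(=O)N(Cc3ccccc3)c3ccccc3)CCC[C@H](C)CCCC(C)C)CC2
F7 | step 11 | (2R,6R)-2-{3-[(2R)-6-(benzyloxy)-2,5,8-trimethyl-3,4-dihydro-2H-chromen-2-yl]propyl}-6,10-dimethylundecan-1-ol | Cc1cc(OCc3ccccc3)c(C)c2c1O[C@](C)(CCC[C@H](CO)CCC[C@H](C)CCCC(C)C)CC2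
F8 | step 11 | (2R,6R)-2-{3-[(2R)-6-(benzyloxy)-2,5,8-trimethyl-3,4-dihydro-2H-chromen-2-yl]propyl}-6,10-dimethylundecyl 4-methylbenzenesulfonate | Cc1cc(OCc3ccccc3)c(C)c2c1O[C@](C)(CCC[C@H](COS(=O)(=O)c3ccc(C)cc3)CCC[C@H](C)CCCC(C)C)CC2
F9 | step 5 | (2R)-2,5,8-trimethyl-2-(4-methylpent-3-en-1-yl)-6-(4,4,5,5-tetramethyl-1,3,2-dioxaborolan-2-yl)-3,4-dihydro-2H-chromene | Cc1cc(B3OC(C)(C)C(C)(C)O3)c(C)c2c1O[C@](C)(CCC=C(C)C)CC2
F10 | step 5 | (2R)-2,5,8-trimethyl-2-(4-methylpent-3-en-1-yl)-3,4-dihydro-2H-chromen-6-ol | Cc1cc(O)c(C)c2c1O[C@](C)(CCC=C(C)C)CC2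
F11 | step 3 | (1E,3R)-1-(2-bromo-5-chloro-3,6-dimethylphenyl)-3,7-dimethylocta-1,6-dien-3-ol | O[C@](C)(CCC=C(C)C)/C=C/c1c(C)c(Cl)cc(C)c1Br
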